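**Strategy**

Everything rests on a late closure of the five-membered ring by joining chromene C5 (the aryl C–Br carbon) to the cyclobutene CH carbon (C4′). The precursor is an aryl-substituted cyclobutene with a single stereocentre, the allylic CH (C1′) that carries the CH2 link to C6 of the bromochromene. An intramolecular reductive Heck reaction exploits this strained C3′=C4′ bond next to the quaternary CMe2 carbon: 5-exo syn-carbopalladation from the tether face gives the cis-fused bicyclo[3.2.0]heptane, palladium lands on aryl-bearing C3′ with no syn β-hydrogen, and formate hydride replaces it with retention. One operation closes the ring and sets two stereocentres, with the catechol ring trans to the new bond.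

Key step: step 13

Remark: primed locants refer to the four-membered ring (C1′ = CH bearing the CH2 link, C2′ = CMe2, C3′ = aryl-bearing carbon, C4′ = remaining CH); unprimed locants refer to the 2H-chromene. The five starting materials are taken as commercial. The sense of induction in step 11 cannot be predicted with confidence; both ligand enantiomers are available and the one that gives the (S) product is to be chosen on a trial run.

**Route**

Step 1
Reactants: 1 2-bromo-4,6-dimethoxybenzaldehyde
Product: 2 2-bromo-4,6-dihydroxybenzaldehyde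
Conditions: BBr3 (4 equiv), CH2Cl2, −78 °C to rt; then H2O
Reagents that add atoms: none
Why: Lewis-acid aryl methyl ether cleavage (boron–oxygen complexation, bromide attack at methyl) should remove both methyl groups and leave the aldehyde and the aryl bromide untouched.

Step 2
Reactants: 2 2-bromo-4,6-dihydroxybenzaldehyde; 3 3-chloro-3-methylbut-1-yne
Product: 4 2-bromo-6-hydroxy-4-[(2-methylbut-3-yn-2-yl)oxy]benzaldehyde
Conditions: DBU, CuCl2·2H2O (1 mol %), MeCN, 0 °C to rt
Reagents that add atoms: none
Why: Copper-catalysed propargylic etherification with the tertiary propargyl chloride should take place at the 4-hydroxyl, which is the more acidic one (para to the aldehyde) and is not held in the hydrogen bond to the carbonyl group.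

Step 3
Reactants: 4 2-bromo-6-hydroxy-4-[(2-methylbut-3-yn-2-yl)oxy]benzaldehyde
Product: 5 2-bromo-6-methoxy-4-[(2-methylbut-3-yn-2-yl)oxy]benzaldehyde
Conditions: MeI, K2CO3, DMF, 40 °C
Reagents that add atoms: iodomethane (MeI), CI
Why: Williamson methylation of the one remaining (chelated) phenol, which is the only nucleophilic site left.

Step 4
Reactants: 5 2-bromo-6-methoxy-4-[(2-methylbut-3-yn-2-yl)oxy]benzaldehyde
Product: 6 5-bromo-7-methoxy-2,2-dimethyl-2H-chromene-6-carbaldehyde
Conditions: PhNEt2, 185 °C
Reagents that add atoms: none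
Why: Aryl propargyl ether Claisen rearrangement followed in the same flask by enolisation, 1,5-hydrogen shift and oxa-6π electrocyclisation; the meta bromine directs the [3,3] shift to its own side and the meta methoxy group directs it to its para position, which is the same carbon, so the pyran ring should form between the ether oxygen and the C–Br carbon.

Step 5
Reactants: 6 5-bromo-7-methoxy-2,2-dimethyl-2H-chromene-6-carbaldehyde
Product: 7 (5-bromo-7-methoxy-2,2-dimethyl-2H-chromen-6-yl)methanol
Conditions: NaBH4, MeOH/THF, 0 °C
Reagents that add atoms: none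
Why: Borohydride reduction of the aryl aldehyde; the chromene alkene and the aryl bromide are inert.

Step 6
Reactants: 7 (5-bromo-7-methoxy-2,2-dimethyl-2H-chromen-6-yl)methanol
Product: 8 5-bromo-6-(chloromethyl)-7-methoxy-2,2-dimethyl-2H-chromene
Conditions: SOCl2, 2,6-lutidine, CH2Cl2, −10 °C; used crude
Reagents that add atoms: thionyl chloride, O=S(Cl)Cl
Why: Chlorodehydroxylation of an activated benzylic alcohol with thionyl chloride; the hindered base removes HCl (protecting the chromene) without quaternising the labile electron-rich benzyl chloride.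

Step 7
Reactants: 9 isobutyryl chloride (2-methylpropanoyl chloride); 10 ethoxyacetylene
Product: 12 3-ethoxy-4,4-dimethylcyclobut-2-en-1-one, via dimethylketene 11 (not isolated)
Conditions: Et3N, Et2O, 0 °C to rt
Reagents that add atoms: none
Why: Dehydrochlorination gives dimethylketene, which undergoes ketene–ynol ether [2+2] cycloaddition; the nucleophilic terminal alkyne carbon bonds to the ketene carbonyl carbon, which fixes the 3-ethoxy-4,4-dimethyl pattern.

Step 8
Reactants: 12 3-ethoxy-4,4-dimethylcyclobut-2-en-1-one
Product: 14 cyclobutenone 4,4-dimethylcyclobut-2-en-1-one, via allylic alcohol 13 (not isolated)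
Conditions: LiAlH4, Et2O, 0 °C; then 1 M HCl, 0 °C
Reagents that add atoms: water, O
Why: 1,2-Hydride reduction of the vinylogous ester to 13, then acid hydrolysis of the enol ether with loss of water (Stork–Danheiser-type carbonyl transposition) should give the enone whose β-carbon lies next to the CMe2 group.

Step 9
Reactants: 15 4-bromobenzene-1,2-diol
Product: 16 4-bromo-1,2-bis(methoxymethoxy)benzene
Conditions: MOMCl, i-Pr2NEt, CH2Cl2, 0 °C to rt
Reagents that add atoms: chloromethyl methyl ether (MOMCl), COCCl
Why: Standard O-alkylation of both phenols to acetal (MOM) ethers, which survive base, organometallics and palladium catalysis and leave under mild acid.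

Step 10
Reactants: 16 4-bromo-1,2-bis(methoxymethoxy)benzene
Product: 18 2-[3,4-bis(methoxymethoxy)phenyl]-4,4,5,5-tetramethyl-1,3,2-dioxaborolane, via aryllithium 17 (not isolated)
Conditions: n-BuLi, THF, −78 °C; then i-PrOBpin, −78 °C to rt
Reagents that add atoms: 2-isopropoxy-4,4,5,5-tetramethyl-1,3,2-dioxaborolane, CC(C)OB1OC(C)(C)C(C)(C)O1
Why: Bromine–lithium exchange is faster than ortho-lithiation at −78 °C, and borylation of the aryllithium with the alkoxyboronate gives the pinacol ester.

Step 11
Reactants: 8 5-bromo-6-(chloromethyl)-7-methoxy-2,2-dimethyl-2H-chromene; 14 4,4-dimethylcyclobut-2-en-1-one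
Product: 21 (S)-3-[(5-bromo-7-methoxy-2,2-dimethyl-2H-chromen-6-yl)methyl]-4,4-dimethylcyclobut-1-en-1-yl trifluoromethanesulfonate, via benzylic Grignard reagent 19 (not isolated), via magnesium enolate 20 (not isolated)
Conditions: Mg, Et2O, 0 °C; then 14, CuBr·SMe2 (5 mol %), Josiphos ligand (R)-1-[(S)-2-(diphenylphosphino)ferrocenyl]ethyldicyclohexylphosphine, C36H44FeP2, or its enantiomer (6 mol %), t-BuOMe, −78 °C; then 2-[N,N-bis(trifluoromethylsulfonyl)amino]-5-chloropyridine, THF, −78 to 0 °C
Reagents that add atoms: 2-[N,N-bis(trifluoromethylsulfonyl)amino]-5-chloropyridine, FC(F)(F)S(=O)(=O)N(c1ccc(Cl)cn1)S(=O)(=O)C(F)(F)F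
Why: Copper-catalysed asymmetric conjugate addition of a Grignard reagent to a strained cyclic enone, followed by O-triflation of the only possible enolate (the other α-carbon is quaternary); the chiral diphosphine–copper complex selects the enone face and so sets the (S) stereocentre at the β-carbon (catalyst control).

Step 12
Reactants: 21 (S)-alkenyl triflate; 18 2-[3,4-bis(methoxymethoxy)phenyl]-4,4,5,5-tetramethyl-1,3,2-dioxaborolane
Product: 22 6-{[(1S)-3-[3,4-bis(methoxymethoxy)phenyl]-2,2-dimethylcyclobut-3-en-1-yl]methyl}-5-bromo-7-methoxy-2,2-dimethyl-2H-chromene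
Conditions: Pd(PPh3)4 (5 mol %), K3PO4, THF/H2O, 40 °C
Reagents that add atoms: none
Why: Suzuki–Miyaura coupling; the strained alkenyl triflate should undergo oxidative addition far faster than the di-ortho-substituted, electron-rich aryl bromide at 40 °C, and the stereocentre is not involved.

Step 13
Reactants: 22 6-{[(1S)-3-[3,4-bis(methoxymethoxy)phenyl]-2,2-dimethylcyclobut-3-en-1-yl]methyl}-5-bromo-7-methoxy-2,2-dimethyl-2H-chromene
Product: 23 bis(methoxymethyl) ether of 24: tetracycle in which C5 is bonded to C4′, so that C5, C6, the CH2 group, C1′ and C4′ form a cyclopentane cis-fused to the cyclobutane, with the 3,4-bis(methoxymethoxy)phenyl group on C3′ trans to the C5–C4′ bond (1′S,3′S,4′R)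
Conditions: Pd(OAc)2 (10 mol %), PPh3 (20 mol %), HCO2Na (3 equiv), Et4NCl, DMF, 90 °C
Reagents that add atoms: none
Why: Zerovalent palladium inserts into the C5–Br bond, the arylpalladium adds syn across the strained C3′=C4′ bond, and the tertiary benzylic alkylpalladium at C3′ (its only β-hydrogen, on C4′, is anti and the other β-carbon is the quaternary C2′) is captured by formate, which loses CO2 and delivers hydride by C–H reductive elimination with retention. The reaction type is the intramolecular reductive Heck reaction, a hydroarylation of a strained alkene. The five-membered ring closes in the 5-exo-trig mode; the 6-endo alternative would give a bridged bicyclo[3.1.1] skeleton and is not expected. The C4′ stereocentre is controlled by the existing (S)-C1′ centre through the one-carbon tether, which can reach only the alkene face on which it sits, so the ring fusion is cis; the C3′ stereocentre is controlled by the syn stereospecificity of insertion and the retentive hydride transfer, which place H cis to the new C5–C4′ bond and the aryl group trans to it, on the face of the two ring-fusion hydrogens. The selectivity needed is insertion ahead of formate reduction of the arylpalladium and reaction at the cyclobutene and not at the chromene alkene; the first is secured by the proximity and strain of the cyclobutene, the second by the fact that the chromene C=C could only close a four-membered ring.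

Step 14
Reactants: 23 bis(methoxymethyl) ether of the target
Product: 24 target CNP0207533.1: the same tetracycle with the free 3,4-dihydroxyphenyl group on C3′ (1′S,3′S,4′R)
Conditions: 2 M HCl, MeOH, 45 °C, argon
Reagents that add atoms: none
Why: Acid-catalysed acetal cleavage (transacetalisation to dimethoxymethane) should free the catechol, while the aryl methyl ether and the 2,2-dimethylchromene tolerate dilute methanolic acid; no stereocentre is touched.

**Compound list**

1 | 2-bromo-4,6-dimethoxybenzaldehyde | COc1cc(OC)c(C=O)c(Br)c1 | starting material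
2 | 2-bromo-4,6-dihydroxybenzaldehyde | Oc1cc(O)c(C=O)c(Br)c1 | intermediate
3 | 3-chloro-3-methylbut-1-yne | CC(C)(Cl)C#C | starting material
4 | 2-bromo-6-hydroxy-4-[(2-methylbut-3-yn-2-yl)oxy]benzaldehyde | C#CC(C)(C)Oc1cc(O)c(C=O)c(Br)c1 | intermediate
5 | 2-bromo-6-methoxy-4-[(2-methylbut-3-yn-2-yl)oxy]benzaldehyde | C#CC(C)(C)Oc1cc(OC)c(C=O)c(Br)c1 | intermediate
6 | 5-bromo-7-methoxy-2,2-dimethyl-2H-chromene-6-carbaldehyde | COc1cc2c(c(Br)c1C=O)C=CC(C)(C)O2 | intermediate
7 | (5-bromo-7-methoxy-2,2-dimethyl-2H-chromen-6-yl)methanol | COc1cc2c(c(Br)c1CO)C=CC(C)(C)O2 | intermediate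
8 | 5-bromo-6-(chloromethyl)-7-methoxy-2,2-dimethyl-2H-chromene | COc1cc2c(c(Br)c1CCl)C=CC(C)(C)O2 | intermediate
9 | isobutyryl chloride (2-methylpropanoyl chloride) | CC(C)C(=O)Cl | starting material
10 | ethoxyacetylene | CCOC#C | starting material
11 | dimethylketene | CC(C)=C=O | intermediate
12 | 3-ethoxy-4,4-dimethylcyclobut-2-en-1-one | CCOC1=CC(=O)C1(C)C | intermediate
13 | 3-ethoxy-4,4-dimethylcyclobut-2-en-1-ol | CCOC1=CC(O)C1(C)C | intermediate
14 | 4,4-dimethylcyclobut-2-en-1-one | O=C1C=CC1(C)C | intermediate
15 | 4-bromobenzene-1,2-diol | Oc1ccc(Br)cc1O | starting material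
16 | 4-bromo-1,2-bis(methoxymethoxy)benzene | COCOc1ccc(Br)cc1OCOC | intermediate
17 | [3,4-bis(methoxymethoxy)phenyl]lithium | COCOc1ccc([Li])cc1OCOC | intermediate
18 | 2-[3,4-bis(methoxymethoxy)phenyl]-4,4,5,5-tetramethyl-1,3,2-dioxaborolane | COCOc1ccc(B2OC(C)(C)C(C)(C)O2)cc1OCOC | intermediate
19 | [(5-bromo-7-methoxy-2,2-dimethyl-2H-chromen-6-yl)methyl]magnesium chloride | COc1cc2c(c(Br)c1C[Mg]Cl)C=CC(C)(C)O2 | intermediate
20 | chloromagnesium (S)-3-[(5-bromo-7-methoxy-2,2-dimethyl-2H-chromen-6-yl)methyl]-4,4-dimethylcyclobut-1-en-1-olate | COc1cc2c(c(Br)c1C[C@H]1C=C(O[Mg]Cl)C1(C)C)C=CC(C)(C)O2 | intermediate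
21 | (S)-3-[(5-bromo-7-methoxy-2,2-dimethyl-2H-chromen-6-yl)methyl]-4,4-dimethylcyclobut-1-en-1-yl trifluoromethanesulfonate | COc1cc2c(c(Br)c1C[C@H]1C=C(OS(=O)(=O)C(F)(F)F)C1(C)C)C=CC(C)(C)O2 | intermediate
22 | 6-{[(1S)-3-[3,4-bis(methoxymethoxy)phenyl]-2,2-dimethylcyclobut-3-en-1-yl]methyl}-5-bromo-7-methoxy-2,2-dimethyl-2H-chromene | COc1cc2c(c(Br)c1C[C@H]1C=C(c3ccc(OCOC)c(OCOC)c3)C1(C)C)C=CC(C)(C)O2 | intermediate
23 | bis(methoxymethyl) ether of the target (1′S,3′S,4′R) | COc1cc2c(c3c1C[C@H]1[C@@H]3[C@H](c3ccc(OCOC)c(OCOC)c3)C1(C)C)C=CC(C)(C)O2 | intermediate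
24 | CNP0207533.1 (1′S,3′S,4′R; ring-fusion hydrogens and the 3,4-dihydroxyphenyl group on one face of the cyclobutane) | COc1cc2c(c3c1C[C@H]1[C@@H]3[C@H](c3ccc(O)c(O)c3)C1(C)C)C=CC(C)(C)O2 | target

**Step count and risks**

Total step count: 14. Longest linear sequence: 10 steps (steps 1 to 6, then 11 to 14).

Steps most likely to fail:

1. Step 11. What may go wrong: Wurtz coupling during magnesium insertion, direct 1,2-addition of the benzylic Grignard reagent to the carbonyl group, and weak facial discrimination at the β-carbon beside the quaternary centre, which would erode enantiomeric purity. Fallback: it sets out from Grignard reagent 19 and vinylogous ester 12. 1,2-Addition at −78 °C and dilute HCl work-up (Stork–Danheiser transposition) should give 3-[(5-bromo-7-methoxy-2,2-dimethyl-2H-chromen-6-yl)methyl]-4,4-dimethylcyclobut-2-en-1-one F1. Copper hydride asymmetric conjugate reduction (Cu(OAc)2·H2O, one enantiomer of Tol-BINAP, polymethylhydrosiloxane, toluene, 0 °C, then Bu4NF) would then set the stereocentre by hydride delivery and give (S)-3-[(5-bromo-7-methoxy-2,2-dimethyl-2H-chromen-6-yl)methyl]-2,2-dimethylcyclobutan-1-one F2. Deprotonation with LiN(SiMe3)2 at −78 °C and O-triflation with the same pyridyl triflimide returns to 21.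

2. Step 13. What may go wrong: formate reduction of the arylpalladium bromide before insertion (hydrodebromination), or sluggish oxidative addition at the di-ortho-substituted C–Br bond. Fallback: it sets out from 22. Bromine–lithium exchange with in situ borylation (i-PrOBpin, then n-BuLi, THF, −78 °C) should give the aryl boronate 6-{[(1S)-3-[3,4-bis(methoxymethoxy)phenyl]-2,2-dimethylcyclobut-3-en-1-yl]methyl}-7-methoxy-2,2-dimethyl-5-(4,4,5,5-tetramethyl-1,3,2-dioxaborolan-2-yl)-2H-chromene F3. Rhodium-catalysed intramolecular hydroarylation ([Rh(cod)OH]2, aqueous KOH, dioxane, 60 °C) would then proceed by transmetalation to an arylrhodium species (monovalent rhodium), syn addition across the cyclobutene and protonolysis of the benzylic C–Rh bond with retention. It needs no hydride source and returns to 23 with the same stereochemical logic.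

3. Step 12. What may go wrong: hydrolysis of the strained alkenyl triflate by aqueous base, and premature oxidative addition at the aryl bromide of the product leading to Heck-type consumption. Fallback: it sets out from magnesium enolate 20. Aqueous NH4Cl quench instead of triflation gives the ketone F2 described above. Addition of aryllithium 17 (precomplexed with CeCl3, THF, −78 °C) should give (3S)-1-[3,4-bis(methoxymethoxy)phenyl]-3-[(5-bromo-7-methoxy-2,2-dimethyl-2H-chromen-6-yl)methyl]-2,2-dimethylcyclobutan-1-ol F4 as a mixture of carbinol epimers. Syn dehydration with methyl N-(triethylammoniosulfonyl)carbamate (toluene, 50 °C) can only go towards the CH2 carbon and returns to 22 without palladium.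

**Further compounds**

F1 | step 11 | 3-[(5-bromo-7-methoxy-2,2-dimethyl-2H-chromen-6-yl)methyl]-4,4-dimethylcyclobut-2-en-1-one | COc1cc2c(c(Br)c1CC1=CC(=O)C1(C)C)C=CC(C)(C)O2
F2 | step 11 | (S)-3-[(5-bromo-7-methoxy-2,2-dimethyl-2H-chromen-6-yl)methyl]-2,2-dimethylcyclobutan-1-one | COc1cc2c(c(Br)c1C[C@H]1CC(=O)C1(C)C)C=CC(C)(C)O2
F3 | step 13 | 6-{[(1S)-3-[3,4-bis(methoxymethoxy)phenyl]-2,2-dimethylcyclobut-3-en-1-yl]methyl}-7-methoxy-2,2-dimethyl-5-(4,4,5,5-tetramethyl-1,3,2-dioxaborolan-2-yl)-2H-chromene | COc1cc2c(c(B3OC(C)(C)C(C)(C)O3)c1C[C@H]1C=C(c3ccc(OCOC)c(OCOC)c3)C1(C)C)C=CC(C)(C)O2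
F4 | step 12 | (3S)-1-[3,4-bis(methoxymethoxy)phenyl]-3-[(5-bromo-7-methoxy-2,2-dimethyl-2H-chromen-6-yl)methyl]-2,2-dimethylcyclobutan-1-ol | COc1cc2c(c(Br)c1C[C@H]1CC(O)(c3ccc(OCOC)c(OCOC)c3)C1(C)C)C=CC(C)(C)O2
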